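The route rests on cutting the cyclohexane at C2–C3 and C1–C6. The key step exploits that ring atoms C2(CH3)2–C1(O) are an α,α-dimethyl ketone enolate in disguise, while C3, C4, C5, C6 and the exocyclic methylene carbon map onto a 1-phosphono-1-carbethoxybuta-1,3-diene. In one operation the regiodefined enolate adds 1,6 to the diene and the phosphonate anion so formed olefinates its own ketone, giving the ring with its quaternary carbon and a tetrasubstituted enoate. The precursor is an acyclic isopropenyl ketone carrying a linalool-derived oxetane; that oxetane later becomes the tertiary peroxide carbon by invertive perhydrolysis, and Sharpless epoxidation sets the ring carbinol.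

Key step: step 7

Remark: locants follow the target name (cyclohexane C1 = carbinol carbon, C2 = C(CH3)2, C6 = C(=CH2); dioxane C3 = CH, C6 = C(CH3)); (R)-(−)-linalool of high enantiomeric purity is assumed as the commercial chiral source.

Step 1
Reactants: 1 (R)-(−)-linalool
Product: 3 (3R)-3,7-dimethyloct-6-ene-1,3-diol, via bis-borane adduct 2 (not isolated)
Conditions: 9-BBN (2.2 equiv), THF, 0 °C to rt; then NaOH, H2O2, 0 °C
Reagents that add atoms: hydrogen peroxide, OO
Why: Brown hydroboration–oxidation, in which 9-BBN adds anti-Markovnikov to the monosubstituted vinyl group much faster than to the trisubstituted alkene and the tertiary carbinol centre is untouched.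

Step 2
Reactants: 3 (3R)-3,7-dimethyloct-6-ene-1,3-diol
Product: 5 (2R)-2-methyl-2-(4-methylpent-3-en-1-yl)oxetane, via primary tosylate 4 (not isolated)
Conditions: n-BuLi (1.0 equiv), THF, 0 °C; TsCl (1.0 equiv); then n-BuLi (1.05 equiv), 0 to 60 °C
Reagents that add atoms: none
Why: Intramolecular Williamson etherification (4-exo-tet) of the tertiary alkoxide onto the primary tosylate, which does not break the C–O bond of the stereocentre and so retains its configuration.

Step 3
Reactants: 5 (2R)-2-methyl-2-(4-methylpent-3-en-1-yl)oxetane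
Product: 6 2,2-dimethyl-3-{2-[(2R)-2-methyloxetan-2-yl]ethyl}oxirane
Conditions: mCPBA, NaHCO3, CH2Cl2, 0 °C
Reagents that add atoms: mCPBA, O=C(OO)c1cccc(Cl)c1
Why: Prilezhaev epoxidation of the only alkene under buffered conditions that spare the oxetane; the oxirane CH centre forms as a mixture that is erased in step 5.

Step 4
Reactants: 6 2,2-dimethyl-3-{2-[(2R)-2-methyloxetan-2-yl]ethyl}oxirane
Product: 7 2-methyl-5-[(2R)-2-methyloxetan-2-yl]pent-1-en-3-ol
Conditions: Et2Al(NC9H18) (diethylaluminium 2,2,6,6-tetramethylpiperidide, 2 equiv), toluene, 0 °C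
Reagents that add atoms: none
Why: Base-promoted epoxide-to-allylic-alcohol isomerisation (syn β-elimination), in which the aluminium amide removes a proton from the unhindered methyl group so that the C–O bond at the dimethyl carbon breaks and the isopropenyl carbinol results.

Step 5
Reactants: 7 2-methyl-5-[(2R)-2-methyloxetan-2-yl]pent-1-en-3-ol
Product: 8 2-methyl-5-[(2R)-2-methyloxetan-2-yl]pent-1-en-3-one
Conditions: Dess–Martin periodinane, NaHCO3, CH2Cl2, 0 °C
Reagents that add atoms: none
Why: Dess–Martin oxidation of the secondary allylic alcohol to the isopropenyl ketone under mild buffered conditions that leave the oxetane intact.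

Step 6
Reactants: 9 triethyl phosphonoacetate, 10 acrolein
Product: 11 ethyl 2-(diethoxyphosphoryl)penta-2,4-dienoate
Conditions: TiCl4, N-methylmorpholine, THF, 0 °C
Reagents that add atoms: none
Why: Knoevenagel condensation (TiCl4/amine variant) of the phosphonoacetate with the aldehyde; the C2=C3 geometry is irrelevant because step 7 passes through a delocalised anion.

Step 7
Reactants: 8 2-methyl-5-[(2R)-2-methyloxetan-2-yl]pent-1-en-3-one, 11 ethyl 2-(diethoxyphosphoryl)penta-2,4-dienoate
Product: 14 ethyl 3,3-dimethyl-2-{2-[(2R)-2-methyloxetan-2-yl]ethyl}cyclohexa-1,5-diene-1-carboxylate, via lithium enolate 12 (not isolated), via phosphonate carbanion 13 (not isolated)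
Conditions: LiBH(s-Bu)3 (L-Selectride, 1.05 equiv), THF, −78 °C; then 11, −78 °C to reflux
Reagents that add atoms: none
Why: Conjugate hydride delivery to the β-unsubstituted isopropenyl ketone should give only the tetrasubstituted enolate 12, whose C(CH3)2 carbon adds to the unsubstituted δ-terminus of the doubly activated diene 11 (first new bond, ring C2–C3), and the phosphonate-stabilised allyl anion 13 then olefinates the ketone carbon intramolecularly (second new bond, ring C1–C6, formed as C=C) with loss of lithium diethyl phosphate. The closest known reaction types are the tandem Michael/intramolecular Horner–Wadsworth–Emmons annulation of 2-phosphonoacrylates and the cyclohexadiene annulation of buta-1,3-dienylphosphonium salts with carbonyl enolates; the step is the vinylogous Michael/Horner–Wadsworth–Emmons [4+2] version. The ring closes by 6-exo-trig attack of the α-phosphono carbon on the carbonyl (γ-attack would need a cyclobutane), and oxaphosphetane collapse makes the closure irreversible. No stereocentre is formed; the step installs the quaternary carbon and the tetrasubstituted enoate that later carries the reagent-controlled epoxidation. It needs enolate regiocontrol (fixed by the enone), δ- over β-attack on 11 (bulky tertiary nucleophile, unsubstituted δ-carbon) and a cis C4=C5 unit in 13 (the allyl anion can equilibrate).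

Step 8
Reactants: 14 ethyl 3,3-dimethyl-2-{2-[(2R)-2-methyloxetan-2-yl]ethyl}cyclohexa-1,5-diene-1-carboxylate
Product: 15 ethyl 3,3-dimethyl-2-{2-[(2R)-2-methyloxetan-2-yl]ethyl}cyclohex-1-ene-1-carboxylate
Conditions: H2 (1 atm), RhCl(PPh3)3 (cat.), benzene–EtOH, rt
Reagents that add atoms: none
Why: Homogeneous catalytic hydrogenation, which should saturate the cis-disubstituted ring alkene and leave the hindered tetrasubstituted enoate.

Step 9
Reactants: 15 ethyl 3,3-dimethyl-2-{2-[(2R)-2-methyloxetan-2-yl]ethyl}cyclohex-1-ene-1-carboxylate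
Product: 16 (3,3-dimethyl-2-{2-[(2R)-2-methyloxetan-2-yl]ethyl}cyclohex-1-en-1-yl)methanol
Conditions: i-Bu2AlH (2.5 equiv), CH2Cl2, −78 to 0 °C
Reagents that add atoms: none
Why: Hydride reduction of the enoate to the primary allylic alcohol at a temperature at which the oxetane is inert.

Step 10
Reactants: 16 (3,3-dimethyl-2-{2-[(2R)-2-methyloxetan-2-yl]ethyl}cyclohex-1-en-1-yl)methanol
Product: 17 [(1S,6S)-5,5-dimethyl-6-{2-[(2R)-2-methyloxetan-2-yl]ethyl}-7-oxabicyclo[4.1.0]heptan-1-yl]methanol
Conditions: Ti(OiPr)4 (cat.), L-(+)-diethyl tartrate (cat.), t-BuOOH, 4 Å molecular sieves, CH2Cl2, −20 °C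
Reagents that add atoms: tert-butyl hydroperoxide, CC(C)(C)OO
Why: Sharpless asymmetric epoxidation, in which the L-(+)-tartrate catalyst delivers oxygen to the face that gives the (S,S)-epoxy alcohol and so fixes the chain-bearing carbon as the future (S)-carbinol under reagent control, independent of the remote oxetane centre.

Step 11
Reactants: 17 [(1S,6S)-5,5-dimethyl-6-{2-[(2R)-2-methyloxetan-2-yl]ethyl}-7-oxabicyclo[4.1.0]heptan-1-yl]methanol
Product: 19 (1S)-2,2-dimethyl-6-methylidene-1-{2-[(2R)-2-methyloxetan-2-yl]ethyl}cyclohexan-1-ol, via epoxy iodide 18 (not isolated)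
Conditions: PPh3, I2, imidazole, THF, 0 °C; then Zn dust, AcOH, EtOH, rt
Reagents that add atoms: none
Why: Garegg–Samuelsson iodination followed by zinc-mediated reductive opening of the 2,3-epoxy iodide (1,3-transposition), in which β-elimination breaks only the oxirane C–O bond at the iodomethyl-bearing carbon, so the tertiary C–O bond keeps its (S) configuration while the exocyclic methylene forms.

Step 12
Reactants: 19 (1S)-2,2-dimethyl-6-methylidene-1-{2-[(2R)-2-methyloxetan-2-yl]ethyl}cyclohexan-1-ol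
Product: 21 triethyl({(1S)-2,2-dimethyl-6-methylidene-1-{2-[(2R)-2-methyloxetan-2-yl]ethyl}cyclohexyl}oxy)silane, via potassium alkoxide 20 (not isolated)
Conditions: KH, THF, 0 °C; then Et3SiCl, 0 °C to rt
Reagents that add atoms: chlorotriethylsilane, CC[Si](Cl)(CC)CC
Why: O-Silylation of the hindered tertiary alkoxide, which masks the ionisable allylic alcohol against the molybdenum and Lewis-acid reagents of later steps without exposing the oxetane to a silyl triflate.

Step 13
Reactants: 21 triethyl({(1S)-2,2-dimethyl-6-methylidene-1-{2-[(2R)-2-methyloxetan-2-yl]ethyl}cyclohexyl}oxy)silane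
Product: 22 (3S)-5-[(1S)-2,2-dimethyl-6-methylidene-1-(triethylsilyloxy)cyclohexyl]-3-hydroperoxy-3-methylpentan-1-ol
Conditions: anhydrous H2O2 in Et2O (excess), MoO2(acac)2 (cat.), rt
Reagents that add atoms: hydrogen peroxide, OO
Why: Molybdenum-catalysed perhydrolysis of a 2,2-disubstituted oxetane, in which H2O2 opens the ring at the tertiary carbon in an SN2-like manner with inversion and thereby sets the peroxide-bearing quaternary centre.

Step 14
Reactants: 22 (3S)-5-[(1S)-2,2-dimethyl-6-methylidene-1-(triethylsilyloxy)cyclohexyl]-3-hydroperoxy-3-methylpentan-1-ol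
Product: 23 (3S)-5-[(1S)-2,2-dimethyl-6-methylidene-1-(triethylsilyloxy)cyclohexyl]-3-methyl-3-[(triethylsilyl)peroxy]pentan-1-ol
Conditions: Et3SiCl (1.05 equiv), Et3N, CH2Cl2, −78 °C
Reagents that add atoms: chlorotriethylsilane, CC[Si](Cl)(CC)CC
Why: Chemoselective O-silylation, in which the far more acidic and α-nucleophilic hydroperoxide should be silylated under amine base at low temperature before the primary alcohol reacts.

Step 15
Reactants: 23 (3S)-5-[(1S)-2,2-dimethyl-6-methylidene-1-(triethylsilyloxy)cyclohexyl]-3-methyl-3-[(triethylsilyl)peroxy]pentan-1-ol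
Product: 24 (3S)-5-[(1S)-2,2-dimethyl-6-methylidene-1-(triethylsilyloxy)cyclohexyl]-3-methyl-3-[(triethylsilyl)peroxy]pentanal
Conditions: Dess–Martin periodinane, NaHCO3, CH2Cl2, 0 °C
Reagents that add atoms: none
Why: Dess–Martin oxidation of the primary alcohol to the aldehyde, with the silyl peroxide, silyl ether and alkene as spectators.

Step 16
Reactants: 24 (3S)-5-[(1S)-2,2-dimethyl-6-methylidene-1-(triethylsilyloxy)cyclohexyl]-3-methyl-3-[(triethylsilyl)peroxy]pentanal
Product: 26 (6S)-6-{2-[(1S)-2,2-dimethyl-6-methylidene-1-(triethylsilyloxy)cyclohexyl]ethyl}-3-methoxy-6-methyl-1,2-dioxane, via silylperoxy enol ether 25 (not isolated)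
Conditions: Ph3P(CH2OMe)Cl, KN(SiMe3)2, THF, −78 to 0 °C; then PPTS (cat.), MeOH–CH2Cl2, rt
Reagents that add atoms: (methoxymethyl)triphenylphosphonium chloride, COC[P+](c1ccccc1)(c1ccccc1)c1ccccc1.[Cl-]
Why: Wittig methoxymethylenation (one-carbon homologation) followed by acid-catalysed methanolysis of the silyl peroxide and 6-exo addition of the freed hydroperoxide to the enol ether (peroxyacetalisation), giving the cyclic peroxy acetal whose acetal carbon is left as a mixture because step 18 ionises it.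

Step 17
Reactants: 27 (4R)-4-benzyl-1,3-thiazolidine-2-thione, 28 propanoyl chloride
Product: 29 (4R)-4-benzyl-3-propanoyl-1,3-thiazolidine-2-thione
Conditions: Et3N, CH2Cl2, 0 °C
Reagents that add atoms: none
Why: N-Acylation of the thiazolidinethione auxiliary by the acid chloride.

Step 18
Reactants: 26 (6S)-6-{2-[(1S)-2,2-dimethyl-6-methylidene-1-(triethylsilyloxy)cyclohexyl]ethyl}-3-methoxy-6-methyl-1,2-dioxane, 29 (4R)-4-benzyl-3-propanoyl-1,3-thiazolidine-2-thione
Product: 31 (4R)-4-benzyl-3-{(2S)-2-[(3S,6R)-6-{2-[(1S)-2,2-dimethyl-6-methylidene-1-(triethylsilyloxy)cyclohexyl]ethyl}-6-methyl-1,2-dioxan-3-yl]propanoyl}-1,3-thiazolidine-2-thione, via titanium enolate 30 (not isolated)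
Conditions: 29, TiCl4, i-Pr2NEt, CH2Cl2, −78 °C; then 26, SnCl4, −78 °C
Reagents that add atoms: none
Why: Proposed new method: SnCl4 should ionise the methoxy peroxyacetal to a cyclic peroxycarbenium ion (the established reactivity of 3-alkoxy-1,2-dioxanes toward silyl ketene acetals and allylsilanes), which the chelated (Z)-chlorotitanium enolate 30 intercepts on its face anti to the benzyl group through an open antiperiplanar transition state; the closest known reaction is the anti-selective addition of chlorotitanium enolates of N-acyl thiazolidinethiones to dialkyl and cyclic O,O-acetals, and by that model the (R)-auxiliary should give the (2S) α-centre and the anti (3S) ring carbon under reagent control, since the quaternary C6 exerts little facial bias.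

Step 19
Reactants: 31 (4R)-4-benzyl-3-{(2S)-2-[(3S,6R)-6-{2-[(1S)-2,2-dimethyl-6-methylidene-1-(triethylsilyloxy)cyclohexyl]ethyl}-6-methyl-1,2-dioxan-3-yl]propanoyl}-1,3-thiazolidine-2-thione
Product: 32 methyl (2S)-2-[(3S,6R)-6-{2-[(1S)-2,2-dimethyl-6-methylidene-1-(triethylsilyloxy)cyclohexyl]ethyl}-6-methyl-1,2-dioxan-3-yl]propanoate
Conditions: MeOH, imidazole, CH2Cl2, rt
Reagents that add atoms: methanol, CO
Why: Nucleophilic acyl substitution (methanolysis of the activated N-acyl thiazolidinethione) under near-neutral conditions that should avoid β-elimination of the peroxide and epimerisation at C2.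

Step 20
Reactants: 32 methyl (2S)-2-[(3S,6R)-6-{2-[(1S)-2,2-dimethyl-6-methylidene-1-(triethylsilyloxy)cyclohexyl]ethyl}-6-methyl-1,2-dioxan-3-yl]propanoate
Product: 33 methyl (2S)-2-[(3S,6R)-6-{2-[(1S)-1-hydroxy-2,2-dimethyl-6-methylidenecyclohexyl]ethyl}-6-methyl-1,2-dioxan-3-yl]propanoate
Conditions: HF·pyridine, pyridine–THF, 0 °C
Reagents that add atoms: none
Why: Fluoride-mediated desilylation of the tertiary silyl ether under buffered conditions that leave the peroxide, the ester and the allylic alcohol intact.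

Compound list
1 | (R)-(−)-linalool, (3R)-3,7-dimethylocta-1,6-dien-3-ol | CC(C)=CCC[C@@](C)(O)C=C | starting material
2 | bis(9-borabicyclo[3.3.1]nonyl) adduct of 1 (O-borinate and terminal C-borane) | CC(C)=CCC[C@@](C)(OB1C2CCCC1CCC2)CCB1C2CCCC1CCC2 | intermediate
3 | (3R)-3,7-dimethyloct-6-ene-1,3-diol | CC(C)=CCC[C@@](C)(O)CCO | intermediate
4 | (3R)-3-hydroxy-3,7-dimethyloct-6-en-1-yl 4-methylbenzenesulfonate | CC(C)=CCC[C@@](C)(O)CCOS(=O)(=O)c1ccc(C)cc1 | intermediate
5 | (2R)-2-methyl-2-(4-methylpent-3-en-1-yl)oxetane | CC(C)=CCC[C@]1(C)CCO1 | intermediate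
6 | 2,2-dimethyl-3-{2-[(2R)-2-methyloxetan-2-yl]ethyl}oxirane (both epimers at the oxirane CH) | CC1(C)OC1CC[C@]1(C)CCO1 | intermediate
7 | 2-methyl-5-[(2R)-2-methyloxetan-2-yl]pent-1-en-3-ol (both carbinol epimers) | C=C(C)C(O)CC[C@]1(C)CCO1 | intermediate
8 | 2-methyl-5-[(2R)-2-methyloxetan-2-yl]pent-1-en-3-one | C=C(C)C(=O)CC[C@]1(C)CCO1 | intermediate
9 | triethyl phosphonoacetate | CCOC(=O)CP(=O)(OCC)OCC | starting material
10 | acrolein | C=CC=O | starting material
11 | ethyl 2-(diethoxyphosphoryl)penta-2,4-dienoate (E/Z mixture at C2=C3) | CCOC(=O)C(=CC=C)P(=O)(OCC)OCC | intermediate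
12 | lithium 2-methyl-5-[(2R)-2-methyloxetan-2-yl]pent-2-en-3-olate | [Li+].CC(C)=C([O-])CC[C@]1(C)CCO1 | intermediate
13 | lithium C2-carbanion of ethyl 2-(diethoxyphosphoryl)-6,6-dimethyl-9-[(2R)-2-methyloxetan-2-yl]-7-oxonon-3-enoate | [Li+].CCOC(=O)[C-](C=CCC(C)(C)C(=O)CC[C@]1(C)CCO1)P(=O)(OCC)OCC | intermediate
14 | ethyl 3,3-dimethyl-2-{2-[(2R)-2-methyloxetan-2-yl]ethyl}cyclohexa-1,5-diene-1-carboxylate | CCOC(=O)C1=C(CC[C@]2(C)CCO2)C(C)(C)CC=C1 | intermediate
15 | ethyl 3,3-dimethyl-2-{2-[(2R)-2-methyloxetan-2-yl]ethyl}cyclohex-1-ene-1-carboxylate | CCOC(=O)C1=C(CC[C@]2(C)CCO2)C(C)(C)CCC1 | intermediate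
16 | (3,3-dimethyl-2-{2-[(2R)-2-methyloxetan-2-yl]ethyl}cyclohex-1-en-1-yl)methanol | OCC1=C(CC[C@]2(C)CCO2)C(C)(C)CCC1 | intermediate
17 | [(1S,6S)-5,5-dimethyl-6-{2-[(2R)-2-methyloxetan-2-yl]ethyl}-7-oxabicyclo[4.1.0]heptan-1-yl]methanol | OC[C@@]12CCCC(C)(C)[C@]1(CC[C@]3(C)CCO3)O2 | intermediate
18 | (1R,6S)-1-(iodomethyl)-5,5-dimethyl-6-{2-[(2R)-2-methyloxetan-2-yl]ethyl}-7-oxabicyclo[4.1.0]heptane | IC[C@@]12CCCC(C)(C)[C@]1(CC[C@]3(C)CCO3)O2 | intermediate
19 | (1S)-2,2-dimethyl-6-methylidene-1-{2-[(2R)-2-methyloxetan-2-yl]ethyl}cyclohexan-1-ol | C=C1CCCC(C)(C)[C@@]1(O)CC[C@]2(C)CCO2 | intermediate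
20 | potassium alkoxide of 19 | [K+].C=C1CCCC(C)(C)[C@@]1([O-])CC[C@]2(C)CCO2 | intermediate
21 | triethyl({(1S)-2,2-dimethyl-6-methylidene-1-{2-[(2R)-2-methyloxetan-2-yl]ethyl}cyclohexyl}oxy)silane | C=C1CCCC(C)(C)[C@@]1(O[Si](CC)(CC)CC)CC[C@]2(C)CCO2 | intermediate
22 | (3S)-5-[(1S)-2,2-dimethyl-6-methylidene-1-(triethylsilyloxy)cyclohexyl]-3-hydroperoxy-3-methylpentan-1-ol | C=C1CCCC(C)(C)[C@@]1(O[Si](CC)(CC)CC)CC[C@@](OO)(C)CCO | intermediate
23 | (3S)-5-[(1S)-2,2-dimethyl-6-methylidene-1-(triethylsilyloxy)cyclohexyl]-3-methyl-3-[(triethylsilyl)peroxy]pentan-1-ol | C=C1CCCC(C)(C)[C@@]1(O[Si](CC)(CC)CC)CC[C@@](OO[Si](CC)(CC)CC)(C)CCO | intermediate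
24 | (3S)-5-[(1S)-2,2-dimethyl-6-methylidene-1-(triethylsilyloxy)cyclohexyl]-3-methyl-3-[(triethylsilyl)peroxy]pentanal | C=C1CCCC(C)(C)[C@@]1(O[Si](CC)(CC)CC)CC[C@@](OO[Si](CC)(CC)CC)(C)CC=O | intermediate
25 | (4S)-6-[(1S)-2,2-dimethyl-6-methylidene-1-(triethylsilyloxy)cyclohexyl]-1-methoxy-4-methyl-4-[(triethylsilyl)peroxy]hex-1-ene (E/Z mixture) | C=C1CCCC(C)(C)[C@@]1(O[Si](CC)(CC)CC)CC[C@@](OO[Si](CC)(CC)CC)(C)CC=COC | intermediate
26 | (6S)-6-{2-[(1S)-2,2-dimethyl-6-methylidene-1-(triethylsilyloxy)cyclohexyl]ethyl}-3-methoxy-6-methyl-1,2-dioxane (both C3 epimers) | C=C1CCCC(C)(C)[C@@]1(O[Si](CC)(CC)CC)CC[C@@]2(C)CCC(OC)OO2 | intermediate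
27 | (4R)-4-benzyl-1,3-thiazolidine-2-thione | S=C1N[C@H](Cc2ccccc2)CS1 | starting material
28 | propanoyl chloride | CCC(=O)Cl | starting material
29 | (4R)-4-benzyl-3-propanoyl-1,3-thiazolidine-2-thione | CCC(=O)N1C(=S)SC[C@H]1Cc1ccccc1 | intermediate
30 | (Z)-trichlorotitanium enolate of 29 | C/C=C(\O[Ti](Cl)(Cl)Cl)N1C(=S)SC[C@H]1Cc1ccccc1 | intermediate
31 | (4R)-4-benzyl-3-{(2S)-2-[(3S,6R)-6-{2-[(1S)-2,2-dimethyl-6-methylidene-1-(triethylsilyloxy)cyclohexyl]ethyl}-6-methyl-1,2-dioxan-3-yl]propanoyl}-1,3-thiazolidine-2-thione | C=C1CCCC(C)(C)[C@@]1(O[Si](CC)(CC)CC)CC[C@@]2(C)CC[C@@H]([C@H](C)C(=O)N3C(=S)SC[C@H]3Cc3ccccc3)OO2 | intermediate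
32 | methyl (2S)-2-[(3S,6R)-6-{2-[(1S)-2,2-dimethyl-6-methylidene-1-(triethylsilyloxy)cyclohexyl]ethyl}-6-methyl-1,2-dioxan-3-yl]propanoate | C=C1CCCC(C)(C)[C@@]1(O[Si](CC)(CC)CC)CC[C@@]2(C)CC[C@@H]([C@H](C)C(=O)OC)OO2 | intermediate
33 | methyl (2S)-2-[(3S,6R)-6-{2-[(1S)-1-hydroxy-2,2-dimethyl-6-methylidenecyclohexyl]ethyl}-6-methyl-1,2-dioxan-3-yl]propanoate | C=C1CCCC(C)(C)[C@@]1(O)CC[C@@]2(C)CC[C@@H]([C@H](C)C(=O)OC)OO2 | target

Total step count: 20. Longest linear sequence: 18 steps (steps 1–5, 7–16 and 18–20).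

Steps most likely to fail

Step 18 (Proposed new method). The addition may show poor facial selectivity at the peroxycarbenium carbon, or the Lewis acid may ionise the allylic silyl ether. The fallback sets out from 26 and returns at 32. It uses the known Lewis-acid-mediated Mukaiyama-type addition of an achiral silyl ketene acetal to 3-alkoxy-1,2-dioxanes: 26 is treated with (E)-1-methoxy-1-(trimethylsilyloxy)prop-1-ene and TiCl4 or Me3SiOTf in CH2Cl2 at −78 °C. This should give 32 directly as a mixture of C2/C3 diastereomers, from which the (2S,3S) isomer is separated by preparative HPLC. Reagent control is given up for separation, and no auxiliary or new intermediate is involved.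

Step 7 (key step). The diene may suffer competing β-(1,4)-addition or anionic oligomerisation, or olefination of the hindered ketone may be sluggish. The fallback sets out from 8 (through the same enolate 12) and returns at 15. Enolate 12 is alkylated with 1-chloro-3-iodopropane to give 7-chloro-4,4-dimethyl-1-[(2R)-2-methyloxetan-2-yl]heptan-3-one F1. Sodium triethyl phosphonoacetate is then alkylated with F1 (NaH, NaI cat., DMF) to give ethyl 2-(diethoxyphosphoryl)-6,6-dimethyl-9-[(2R)-2-methyloxetan-2-yl]-7-oxononanoate F2. Ring closure by intramolecular Horner–Wadsworth–Emmons olefination (NaH, toluene, reflux) should give 15 directly, which also makes step 8 unnecessary.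

Step 16. The basic ylide may trigger β-elimination of the silyl peroxide from the aldehyde before olefination. The fallback sets out from 24 and returns at 26. The peroxide silyl group is removed first (HF·pyridine, 1 equiv, THF, −20 °C), so that the hydroperoxy aldehyde closes to the cyclic peroxy hemiacetal (5S)-5-{2-[(1S)-2,2-dimethyl-6-methylidene-1-(triethylsilyloxy)cyclohexyl]ethyl}-5-methyl-1,2-dioxolan-3-ol F3, whose conjugate base cannot eliminate. Wittig methoxymethylenation of F3 with excess ylide should give (4S)-6-[(1S)-2,2-dimethyl-6-methylidene-1-(triethylsilyloxy)cyclohexyl]-4-hydroperoxy-1-methoxy-4-methylhex-1-ene F4, and PPTS in CH2Cl2 then closes F4 to 26.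

Further compounds
F0 | step 18 | none | none
F1 | step 7 | 7-chloro-4,4-dimethyl-1-[(2R)-2-methyloxetan-2-yl]heptan-3-one | ClCCCC(C)(C)C(=O)CC[C@]1(C)CCO1
F2 | step 7 | ethyl 2-(diethoxyphosphoryl)-6,6-dimethyl-9-[(2R)-2-methyloxetan-2-yl]-7-oxononanoate | CCOC(=O)C(CCCC(C)(C)C(=O)CC[C@]1(C)CCO1)P(=O)(OCC)OCC
F3 | step 16 | (5S)-5-{2-[(1S)-2,2-dimethyl-6-methylidene-1-(triethylsilyloxy)cyclohexyl]ethyl}-5-methyl-1,2-dioxolan-3-ol | C=C1CCCC(C)(C)[C@@]1(O[Si](CC)(CC)CC)CC[C@@]2(C)CC(O)OO2
F4 | step 16 | (4S)-6-[(1S)-2,2-dimethyl-6-methylidene-1-(triethylsilyloxy)cyclohexyl]-4-hydroperoxy-1-methoxy-4-methylhex-1-ene | C=C1CCCC(C)(C)[C@@]1(O[Si](CC)(CC)CC)CC[C@@](OO)(C)CC=COC
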